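**Retrosynthetic overview**
- Feature: the A ring (C4a, C5, C6, C7, C8, C8a, with oxygens on C5, C7 and C8a) is C3-symmetric phloroglucinol (1), so a pyranone can be fused onto any of its C–C(OH) edges without regiocontrol, and the two unused hydroxyls become 5-OH and 7-OH.
- The C2–C3 unit with the B ring comes from ethyl methoxyacetate (2) and 4-methoxybenzoyl chloride (3), joined by crossed Claisen acylation to the α-methoxy aroylacetate 4.
- Key disconnection (retro-Mentzer): C4–C4a and O1–C2 of the pyranone, leading back to 1 + 4; forward, ketene 5 and diketone 6 lead to flavone 7. The C ring is the only ring formed; the A and B rings are bought.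
- End game: O-demethylation to kaempferol 8, sulfation of O3, O7 and O4' (pyridinium salt 9, isolated as potassium salt 10), then protonation to the target 11.

Key step: step 2

Assumption: the target has no stereocentre, so nothing needs to be controlled for the "single enantiomer"; the free tri(hydrogen sulfate) as drawn is expected to be acid-labile, so it is released only in the last step from the stable tripotassium salt.

**Step 1**
Reactants: 2 ethyl methoxyacetate; 3 4-methoxybenzoyl chloride
Product: 4 ethyl 2-methoxy-3-(4-methoxyphenyl)-3-oxopropanoate (racemic)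
Conditions: LDA (2.1 equiv), 2 (2.1 equiv), THF, −78 °C; then 3 (1.0 equiv), −78 → −20 °C; aq NH4Cl
Reagents that add atoms: none
Why: Crossed Claisen acylation in which the chelated lithium enolate of the α-alkoxy ester C-acylates the aroyl chloride, the second equivalent of enolate deprotonating the more acidic β-ketoester as it forms so that double acylation should be suppressed; the new α-stereocentre is racemic and disappears in step 2.

**Step 2**
Reactants: 1 phloroglucinol (anhydrous); 4 ethyl 2-methoxy-3-(4-methoxyphenyl)-3-oxopropanoate
Product: 7 5,7-dihydroxy-3-methoxy-2-(4-methoxyphenyl)-4H-chromen-4-one, via aroyl(methoxy)ketene 5 (not isolated), via aryl 1,3-diketone 6 (not isolated)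
Conditions: 1 (1.0 equiv), 4 (1.5 equiv), neat melt, 240–250 °C, Ar sweep (EtOH and H2O distilled out), 2–3 h
Reagents that add atoms: none
Why: This is the Mentzer pyrone synthesis (thermal, acid-free condensation of a phenol with a β-ketoester), the established way from phloroglucinol and aroylacetates to 5,7-dihydroxyflavones, here run with an α-methoxy aroylacetate. Above about 200 °C the enol of 4 should expel ethanol to give the aroyl(methoxy)ketene 5, which C-acylates the very nucleophilic ring carbon of 1 (C4–C4a bond) to give the 2,4,6-trihydroxyaryl 1,3-diketone 6. The ortho hydroxyl of 6 then adds to the aroyl carbonyl (6-exo-trig closure of O1–C2, forming the pyranone C ring) and the hemiketal loses water to the aromatic chromen-4-one; no stereocentre remains, because the α-carbon of 4 and 6 becomes sp2 C3. Regiochemistry on the A ring needs no control, since all three ring CH carbons and all three hydroxyls of 1 are equivalent. The selectivity that matters is chromone over coumarin (Pechmann mode): without acid the aroyl ketone is not activated for attack by the ring carbon, and any aryl ester from O-acylation should revert to ketene and phenol at this temperature, whereas C-acylation is irreversible. A second annulation is disfavoured because the chelated acyl group deactivates the ring of 7, and the excess of 4 makes up for ketene lost to the water that is released.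

**Step 3**
Reactants: 7 5,7-dihydroxy-3-methoxy-2-(4-methoxyphenyl)-4H-chromen-4-one
Product: 8 kaempferol (3,5,7-trihydroxy-2-(4-hydroxyphenyl)-4H-chromen-4-one)
Conditions: BBr3 (8 equiv), CH2Cl2, −78 °C → rt, 16 h; MeOH, then H2O
Reagents that add atoms: none
Why: Lewis-acid ether cleavage with BBr3 (bromide attack on the methyl group of the boron-bound ether) should remove both methyl ethers, the 3-OMe helped by the neighbouring carbonyl and the 4'-OMe needing excess reagent at room temperature, while the flavone core is inert and the aryl borates hydrolyse on work-up.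

**Step 4**
Reactants: 8 kaempferol
Product: 10 tripotassium kaempferol 3,7,4'-trisulfate, via tris(pyridinium) trisulfate 9 (not isolated)
Conditions: SO3·pyridine (6–9 equiv), pyridine, 25 → 45 °C, HPLC control; then KOAc, MeOH; Sephadex LH-20 (H2O → MeOH)
Reagents that add atoms: sulfur trioxide–pyridine complex, O=S(=O)([O-])[n+]1ccccc1; potassium acetate, CC(=O)[O-].[K+]
Why: O-Sulfation of phenols with an SO3–amine complex should take the 7-, 4'- and 3-hydroxyls, whereas 5-OH, held in a six-membered hydrogen bond to the C4 carbonyl and the least nucleophilic, is expected to stay free at this temperature because its sulfation needs forcing conditions; potassium acetate then precipitates the stable salt.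

**Step 5**
Reactants: 10 tripotassium kaempferol 3,7,4'-trisulfate
Product: 11 kaempferol 3,7,4'-tri-O-sulfate (5-hydroxy-4-oxo-2-[4-(sulfooxy)phenyl]-4H-chromene-3,7-diyl bis(hydrogen sulfate))
Conditions: Dowex 50W-X8 (H+ form), H2O, 0–5 °C; eluate freeze-dried at once
Reagents that add atoms: none
Why: Cation exchange on a strong-acid resin replaces K+ by H+ without any soluble acid being added; because aryl hydrogen sulfates hydrolyse under acid catalysis, the exchange is run cold and dilute and the solution is frozen immediately, with salt 10 remaining the storage form.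

**Compound list**
1 | phloroglucinol (benzene-1,3,5-triol) | Oc1cc(O)cc(O)c1 | starting material
2 | ethyl methoxyacetate | CCOC(=O)COC | starting material
3 | 4-methoxybenzoyl chloride | COc1ccc(cc1)C(Cl)=O | starting material
4 | ethyl 2-methoxy-3-(4-methoxyphenyl)-3-oxopropanoate (racemic) | CCOC(=O)C(OC)C(=O)c1ccc(OC)cc1 | intermediate
5 | aroyl(methoxy)ketene, 2-methoxy-3-(4-methoxyphenyl)-3-oxoprop-1-en-1-one | COC(=C=O)C(=O)c1ccc(OC)cc1 | intermediate (not isolated)
6 | 2-methoxy-1-(4-methoxyphenyl)-3-(2,4,6-trihydroxyphenyl)propane-1,3-dione (racemic) | COC(C(=O)c1ccc(OC)cc1)C(=O)c1c(O)cc(O)cc1O | intermediate (not isolated)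
7 | 5,7-dihydroxy-3-methoxy-2-(4-methoxyphenyl)-4H-chromen-4-one | O=c1c(OC)c(-c2ccc(OC)cc2)oc2cc(O)cc(O)c12 | intermediate
8 | kaempferol | O=c1c(O)c(-c2ccc(O)cc2)oc2cc(O)cc(O)c12 | intermediate
9 | tris(pyridinium) kaempferol 3,7,4'-trisulfate | O=c1c(OS(=O)(=O)[O-])c(-c2ccc(OS(=O)(=O)[O-])cc2)oc2cc(OS(=O)(=O)[O-])cc(O)c12.c1cc[nH+]cc1.c1cc[nH+]cc1.c1cc[nH+]cc1 | intermediate (not isolated)
10 | tripotassium kaempferol 3,7,4'-trisulfate | O=c1c(OS(=O)(=O)[O-])c(-c2ccc(OS(=O)(=O)[O-])cc2)oc2cc(OS(=O)(=O)[O-])cc(O)c12.[K+].[K+].[K+] | intermediate
11 | kaempferol 3,7,4'-tri-O-sulfate (achiral) | O=c1c(OS(=O)(=O)O)c(-c2ccc(OS(=O)(=O)O)cc2)oc2cc(OS(=O)(=O)O)cc(O)c12 | target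

**Total step count:** 5
**Longest linear sequence:** 5 steps (2 + 3 → 4 → 7 → 8 → 10 → 11; phloroglucinol 1 enters at step 2)

**Steps most likely to fail**

Step 2 (Mentzer annulation). At 240–250 °C the acylketene may be intercepted by the water of cyclodehydration (hydrolysis, then decarboxylation), the ketoester may char before C-acylation, or O-acylation followed by Pechmann-type closure may divert material to the coumarin series. The fallback is a Hoesch acylation followed by an Allan–Robinson flavone synthesis; it sets out from 1 and returns at 7. Compound 1 is condensed with methoxyacetonitrile (ZnCl2, HCl gas, Et2O, 0 °C) to the ketiminium chloride F1, which is hydrolysed in hot water to 2-methoxy-1-(2,4,6-trihydroxyphenyl)ethanone F2. Heating F2 with 4-methoxybenzoic anhydride and sodium 4-methoxybenzoate (170–180 °C) builds the pyranone by O-aroylation, acyl transfer to the α-carbon and cyclodehydration, giving the flavone mainly as its 7-O-(4-methoxybenzoyl) ester F3. Brief treatment of F3 with aqueous ethanolic KOH and acidification frees 7.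

Step 4 (tris-sulfation). Sulfation may stop short at the hydrogen-bonded, flanked 3-OH or run on to 5-OH, giving mixtures of very polar salts that are hard to separate and to assign. The fallback uses protected sulfate diesters; it sets out from 8 and returns at 10. Compound 8 is treated with 2,2,2-trichloroethyl chlorosulfate (3.3 equiv), Et3N and DMAP in THF (0 °C → rt) to give the neutral kaempferol 3,7,4'-tris(2,2,2-trichloroethyl sulfate) F4, which can be purified on silica and its substitution pattern checked. Zinc dust and ammonium formate in methanol unmask all three sulfates by reductive fragmentation to triammonium kaempferol 3,7,4'-trisulfate F5. Cation exchange of F5 with potassium acetate in methanol gives 10.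

Step 5 (release of the free acid). Sulfate may be lost by acid-catalysed, autocatalytic hydrolysis while the free acid sits on the strongly acidic resin bed or is concentrated. The fallback is metathesis by precipitation of barium sulfate; it sets out from the pyridinium salt 9 and returns at 11. The crude aqueous solution of 9 is brought to pH 7–8 with Ba(OH)2, which removes inorganic sulfate as BaSO4 and liberates pyridine; the filtrate, passed over Sephadex LH-20, gives tribarium bis(kaempferol 3,7,4'-trisulfate) F6. A cold dilute solution of F6 is titrated with just under one equivalent of H2SO4 per barium and the BaSO4 is centrifuged off. The resulting solution of 11, free of resin contact and of excess mineral acid, is freeze-dried directly or used as such.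

**Further compounds**
F1 | step 2 | 2-methoxy-1-(2,4,6-trihydroxyphenyl)ethan-1-iminium chloride | COCC(=[NH2+])c1c(O)cc(O)cc1O.[Cl-]
F2 | step 2 | 2-methoxy-1-(2,4,6-trihydroxyphenyl)ethanone | COCC(=O)c1c(O)cc(O)cc1O
F3 | step 2 | 5-hydroxy-3-methoxy-2-(4-methoxyphenyl)-4-oxo-4H-chromen-7-yl 4-methoxybenzoate | COc1ccc(cc1)C(=O)Oc1cc(O)c2c(c1)oc(-c1ccc(OC)cc1)c(OC)c2=O
F4 | step 4 | kaempferol 3,7,4'-tris(2,2,2-trichloroethyl sulfate) | O=c1c(OS(=O)(=O)OCC(Cl)(Cl)Cl)c(-c2ccc(OS(=O)(=O)OCC(Cl)(Cl)Cl)cc2)oc2cc(OS(=O)(=O)OCC(Cl)(Cl)Cl)cc(O)c12
F5 | step 4 | triammonium kaempferol 3,7,4'-trisulfate | O=c1c(OS(=O)(=O)[O-])c(-c2ccc(OS(=O)(=O)[O-])cc2)oc2cc(OS(=O)(=O)[O-])cc(O)c12.[NH4+].[NH4+].[NH4+]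
F6 | step 5 | tribarium bis(kaempferol 3,7,4'-trisulfate) | O=c1c(OS(=O)(=O)[O-])c(-c2ccc(OS(=O)(=O)[O-])cc2)oc2cc(OS(=O)(=O)[O-])cc(O)c12.O=c1c(OS(=O)(=O)[O-])c(-c2ccc(OS(=O)(=O)[O-])cc2)oc2cc(OS(=O)(=O)[O-])cc(O)c12.[Ba+2].[Ba+2].[Ba+2]
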